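**Plan**
- Retrosynthesis: the C3–O ester bond is cut first, giving the core alcohol and the Z,Z-diester acid. The diosphenol is traced back to a 9,10-epoxy-8-ketone, the C3 hydroxyl to a C–H and the C8 ketone to an allylic CH2, which leaves (+)-aristolochene. Its C6–C7, C5–C10 and C5–CH3 bonds are then cut together, back to farnesyl diphosphate.
- Forward: farnesol is made into the diphosphate, and one cyclase step closes the ten-membered ring and then rings A and B. C8, C3 and C9/C10 are oxidised in that order, the side-chain acid (angelic acid plus a Z-selective olefination) is joined at C3, and the epoxide is opened to the diosphenol last.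
- Enabling feature (eremophilane numbering; ring A = C1–C5 and C10, ring B = C5–C10): the cis methyls on C4 and on quaternary C5, next to C9=C10, are the trace of the eudesmyl-cation hydride and methyl shifts. Aristolochene synthase performs these with the absolute sense of the target.
- Stereochemistry: C4 and C5 come from the cyclase and C3 from the hydroxylase (equatorial, trans to the C4 methyl). Both Z alkenes come from angelic acid and the olefination. The centres at C7, C9 and C10 are transient.

Key step: step 3

Remark: the salts of 3 are drawn as the free acid. The epoxide of 9 and 21 is drawn with oxygen syn to the C5 methyl (steroid analogy); the anti isomer would serve equally. The C3 hydroxylase of step 5 is assumed to be cloned from a fungus that makes 3-oxygenated eremophilanes.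

**Route**

Step 1
Reactants: 1 (2E,6E)-farnesol
Product: 2 (2E,6E)-farnesyl bromide
Conditions: PBr3 (0.4 equiv), Et2O, −10 °C; used crude
Reagents that add atoms: phosphorus tribromide, BrP(Br)Br
Why: SN2 bromination of a primary allylic alcohol through its phosphite ester at low temperature should give the bromide without allylic transposition or loss of the 2E geometry.

Step 2
Reactants: 2 (2E,6E)-farnesyl bromide
Product: 3 (2E,6E)-farnesyl diphosphate (handled as the tris-ammonium salt)
Conditions: (Bu4N)3HP2O7 (2 equiv), MeCN, rt; cation exchange (NH4+ form), NH4HCO3 buffer; lyophilisation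
Reagents that add atoms: tris(tetrabutylammonium) hydrogen diphosphate, CCCC[N+](CCCC)(CCCC)CCCC.CCCC[N+](CCCC)(CCCC)CCCC.CCCC[N+](CCCC)(CCCC)CCCC.OP(=O)([O-])OP(=O)([O-])[O-]
Why: SN2 diphosphorylation of an allylic bromide by the soluble diphosphate salt is the standard entry to prenyl diphosphates and leaves both trisubstituted alkenes untouched.

Step 3
Reactants: 3 (2E,6E)-farnesyl diphosphate
Product: 5 (+)-aristolochene, via (S)-germacrene A 4 (not isolated)
Conditions: recombinant Aspergillus terreus aristolochene synthase (from Escherichia coli), MgCl2 (5 mM), HEPES buffer pH 7.5, glycerol, pentane overlay, 30 °C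
Reagents that add atoms: none
Why: Mg2+-assisted loss of diphosphate gives the farnesyl cation, which the distal chain alkene captures in a 10-exo closure (chain C1–C10, the C6–C7 bond of the eremophilane) to give, after loss of a proton, enzyme-bound germacrene A; reprotonation at C1 then triggers a transannular cation–alkene closure (new C5–C10 bond, 6-endo for ring A and 6-exo for ring B) to the eudesm-4-yl cation, followed by a 1,2-hydride shift from C5 to C4, a 1,2-methyl shift from C10 to C5 and loss of a C9 proton. The closest known reaction type is a cation–olefin polycyclisation with Wagner–Meerwein shifts, here the native reaction of this terpene cyclase. C7 is set in the macrocyclisation by the alkene face that the folded chain presents, C4 by the hydride delivery and C5 by the methyl shift anti to it; because the substrate is achiral, all three are fixed by the active-site contour. The step needs the cascade to stop at the eremophilane stage with a single deprotonation at C9, which no acid in solution achieves. The Aspergillus enzyme is chosen because it releases aristolochene alone, whereas the Penicillium roqueforti enzyme leaks some germacrene A and valencene.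

Step 4
Reactants: 5 (+)-aristolochene
Product: 6 (4S,5R,7S)-eremophila-9,11-dien-8-one
Conditions: Rh2(cap)4 (1 mol %; cap = caprolactamate), tBuOOH (70 % in water, 5 equiv), NaHCO3, 1,2-dichloroethane, 40 °C; stopped short of full conversion
Reagents that add atoms: tert-butyl hydroperoxide, CC(C)(C)OO
Why: Radical allylic oxidation (hydrogen abstraction by tert-butylperoxyl, mixed peroxide, elimination to the enone) should attack C8 because that abstraction gives the allyl radical with a tertiary terminus at C10 and oxygen then enters at the unhindered secondary end, the same preference that turns valencene into nootkatone.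

Step 5
Reactants: 6 (4S,5R,7S)-eremophila-9,11-dien-8-one
Product: 7 (3R,4R,5R,7S)-3-hydroxyeremophila-9,11-dien-8-one
Conditions: recombinant fungal eremophilane C3-hydroxylase (cytochrome P450 with its NADPH–P450 reductase, yeast microsomes), NADP+ (cat.), D-glucose, glucose dehydrogenase, air, phosphate buffer pH 7.4, 2-hydroxypropyl-β-cyclodextrin, 28 °C
Reagents that add atoms: dioxygen, O=O
Why: Proposed new method: the iron-oxo species of the heme abstracts the C3 hydrogen that the pocket presents and returns hydroxyl with retention, which is the only direct way to reach this methylene three bonds from any functional group; the closest known reactions are the C3 hydroxylations that fungal eremophilane pathways carry out on this 8-ketone and the recombinant plant 5-epi-aristolochene 1,3-dihydroxylase acting on the C5-epimeric skeleton, and the 3R outcome is expected because the fungal 3-oxygenated eremophilanes share it, while oxidation at C1, C2 or the alkenes is the selectivity to be screened among candidate enzymes.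

Step 6
Reactants: 7 (3R,4R,5R,7S)-3-hydroxyeremophila-9,11-dien-8-one
Product: 9 (3R,4R,5R,9R,10R)-9,10-epoxy-3-hydroxyeremophil-7(11)-en-8-one, via isopetasol 8 (not isolated)
Conditions: NaOH (0.5 M aq), MeOH, rt; then 30 % H2O2, 0 °C → rt
Reagents that add atoms: hydrogen peroxide, OO
Why: Base first moves the isopropenyl double bond into conjugation (the petasin-to-isopetasin isomerisation) and the Weitz–Scheffer epoxidation then takes the ring enone bond C9=C10 and not the tetrasubstituted isopropylidene, as in the conversion of piperitenone into its ring oxide; hydroperoxide adds at C10 mainly syn to the C5 methyl as in 4-en-3-one steroids, and the face does not matter because C9 and C10 return to sp2 in step 14.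

Step 7
Reactants: 10 angelic acid; 11 2-bromoethanol
Product: 12 2-hydroxyethyl (2Z)-2-methylbut-2-enoate
Conditions: K2CO3, DMF, 40 °C
Reagents that add atoms: none
Why: O-alkylation of the carboxylate (SN2) forms the ester without activating the acyl carbon, so the Z geometry of the angelate cannot leak to the tiglate.

Step 8
Reactants: 12 2-hydroxyethyl (2Z)-2-methylbut-2-enoate
Product: 13 2-oxoethyl (2Z)-2-methylbut-2-enoate
Conditions: Dess–Martin periodinane, NaHCO3, CH2Cl2, rt; used directly
Reagents that add atoms: none
Why: Dess–Martin oxidation of a primary alcohol stops at the aldehyde under buffered neutral conditions that leave the conjugated ester alone.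

Step 9
Reactants: 14 tert-butyl bromoacetate; 15 diphenyl phosphite
Product: 16 tert-butyl 2-(diphenoxyphosphoryl)acetate
Conditions: Et3N, CH2Cl2, 0 °C → rt
Reagents that add atoms: none
Why: Michaelis–Becker alkylation of the phosphite with the reactive α-bromo ester gives the diaryl phosphonoacetate needed for Z-selective olefination, with a tert-butyl ester that acid alone can later remove.

Step 10
Reactants: 16 tert-butyl 2-(diphenoxyphosphoryl)acetate
Product: 17 tert-butyl 2-(diphenoxyphosphoryl)propanoate (racemic)
Conditions: NaH, MeI (1.05 equiv), DMSO, rt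
Reagents that add atoms: iodomethane, CI
Why: C-alkylation of the stabilised phosphonoacetate anion with one equivalent of iodomethane gives the α-methyl reagent, whose stereocentre disappears in the next step.

Step 11
Reactants: 13 2-oxoethyl (2Z)-2-methylbut-2-enoate; 17 tert-butyl 2-(diphenoxyphosphoryl)propanoate
Product: 18 tert-butyl (2Z)-2-methyl-4-{[(2Z)-2-methylbut-2-enoyl]oxy}but-2-enoate
Conditions: NaH, THF, −78 → −20 °C
Reagents that add atoms: none
Why: Horner–Wadsworth–Emmons olefination with a diaryl phosphonate (the Z-selective variant) collapses the kinetic adduct quickly because of the electron-poor aryloxy groups and so places the ester cis to the CH2O chain; the minor E isomer is removed by chromatography.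

Step 12
Reactants: 18 tert-butyl (2Z)-2-methyl-4-{[(2Z)-2-methylbut-2-enoyl]oxy}but-2-enoate
Product: 19 (2Z)-2-methyl-4-{[(2Z)-2-methylbut-2-enoyl]oxy}but-2-enoic acid
Conditions: CF3CO2H, CH2Cl2, 0 °C
Reagents that add atoms: none
Why: Acidolysis of the tert-butyl ester (E1 loss of isobutene) frees the acid without base or nucleophile that could cleave the allylic angelate, and since O4 stays acylated the Z acid cannot close to the butenolide.

Step 13
Reactants: 19 (2Z)-2-methyl-4-{[(2Z)-2-methylbut-2-enoyl]oxy}but-2-enoic acid; 9 (3R,4R,5R,9R,10R)-9,10-epoxy-3-hydroxyeremophil-7(11)-en-8-one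
Product: 21 (3R,4R,5R,9R,10R)-9,10-epoxy-8-oxoeremophil-7(11)-en-3-yl (2Z)-2-methyl-4-{[(2Z)-2-methylbut-2-enoyl]oxy}but-2-enoate, via mixed anhydride 20 (not isolated)
Conditions: 2,4,6-trichlorobenzoyl chloride, Et3N, toluene, rt; then 9, DMAP, toluene, rt
Reagents that add atoms: 2,4,6-trichlorobenzoyl chloride, O=C(Cl)c1c(Cl)cc(Cl)cc1Cl (its atoms are carried only by 20)
Why: Yamaguchi esterification acylates the hindered equatorial C3 hydroxyl through the acylpyridinium of the less hindered carbonyl of the mixed anhydride, a protocol that keeps Z-2-methylbut-2-enoyl units intact, and C3 keeps its configuration because its C–O bond is not touched.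

Step 14
Reactants: 21 (3R,4R,5R,9R,10R)-9,10-epoxy-8-oxoeremophil-7(11)-en-3-yl (2Z)-2-methyl-4-{[(2Z)-2-methylbut-2-enoyl]oxy}but-2-enoate
Product: 22 (3R,4R,5R)-9-hydroxy-8-oxoeremophila-7(11),9-dien-3-yl (2Z)-2-methyl-4-{[(2Z)-2-methylbut-2-enoyl]oxy}but-2-enoate (CNP0301409.1)
Conditions: conc. H2SO4 (cat.), AcOH, 15 °C
Reagents that add atoms: none
Why: Acid-catalysed isomerisation of an α,β-epoxy ketone to the diosphenol (opening at the tertiary C10, loss of the C9 proton), the reaction that turns 4,5-epoxy-3-keto steroids into 4-hydroxy-4-en-3-ones, should give the 9-hydroxy-9-en-8-one from either epoxide face under conditions that carboxylic esters normally survive.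

**Compound list**

1 | (2E,6E)-farnesol | CC(C)=CCC/C(C)=C/CC/C(C)=C/CO | starting material
2 | (2E,6E)-farnesyl bromide | CC(C)=CCC/C(C)=C/CC/C(C)=C/CBr | intermediate
3 | (2E,6E)-farnesyl diphosphate | CC(C)=CCC/C(C)=C/CC/C(C)=C/COP(=O)(O)OP(=O)(O)O | intermediate
4 | (S)-germacrene A | CC(=C)[C@@H]1C/C=C(C)/CC/C=C(C)/CC1 | intermediate
5 | (+)-aristolochene, (4S,5R,7S)-eremophila-9,11-diene | C1CCC2=CC[C@H](C(C)=C)C[C@]2(C)[C@H]1C | intermediate
6 | (4S,5R,7S)-eremophila-9,11-dien-8-one | C1CCC2=CC(=O)[C@H](C(C)=C)C[C@]2(C)[C@H]1C | intermediate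
7 | (3R,4R,5R,7S)-3-hydroxyeremophila-9,11-dien-8-one | O[C@@H]1CCC2=CC(=O)[C@H](C(C)=C)C[C@]2(C)[C@H]1C | intermediate
8 | isopetasol, (3R,4R,5R)-3-hydroxyeremophila-7(11),9-dien-8-one | O[C@@H]1CCC2=CC(=O)C(=C(C)C)C[C@]2(C)[C@H]1C | intermediate
9 | (3R,4R,5R,9R,10R)-9,10-epoxy-3-hydroxyeremophil-7(11)-en-8-one | O[C@@H]1CC[C@]23O[C@H]2C(=O)C(=C(C)C)C[C@]3(C)[C@H]1C | intermediate
10 | angelic acid, (2Z)-2-methylbut-2-enoic acid | C/C=C(/C)C(=O)O | starting material
11 | 2-bromoethanol | OCCBr | starting material
12 | 2-hydroxyethyl (2Z)-2-methylbut-2-enoate | C/C=C(/C)C(=O)OCCO | intermediate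
13 | 2-oxoethyl (2Z)-2-methylbut-2-enoate | C/C=C(/C)C(=O)OCC=O | intermediate
14 | tert-butyl bromoacetate | CC(C)(C)OC(=O)CBr | starting material
15 | diphenyl phosphite | O=[PH](Oc1ccccc1)Oc1ccccc1 | starting material
16 | tert-butyl 2-(diphenoxyphosphoryl)acetate | CC(C)(C)OC(=O)CP(=O)(Oc1ccccc1)Oc1ccccc1 | intermediate
17 | tert-butyl 2-(diphenoxyphosphoryl)propanoate (racemic) | CC(C(=O)OC(C)(C)C)P(=O)(Oc1ccccc1)Oc1ccccc1 | intermediate
18 | tert-butyl (2Z)-2-methyl-4-{[(2Z)-2-methylbut-2-enoyl]oxy}but-2-enoate | C/C=C(/C)C(=O)OC/C=C(/C)C(=O)OC(C)(C)C | intermediate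
19 | (2Z)-2-methyl-4-{[(2Z)-2-methylbut-2-enoyl]oxy}but-2-enoic acid | C/C=C(/C)C(=O)OC/C=C(/C)C(=O)O | intermediate
20 | mixed anhydride of 19 with 2,4,6-trichlorobenzoic acid | C/C=C(/C)C(=O)OC/C=C(/C)C(=O)OC(=O)c1c(Cl)cc(Cl)cc1Cl | intermediate
21 | (3R,4R,5R,9R,10R)-9,10-epoxy-8-oxoeremophil-7(11)-en-3-yl (2Z)-2-methyl-4-{[(2Z)-2-methylbut-2-enoyl]oxy}but-2-enoate | C/C=C(/C)C(=O)OC/C=C(/C)C(=O)O[C@@H]1CC[C@]23O[C@H]2C(=O)C(=C(C)C)C[C@]3(C)[C@H]1C | intermediate
22 | (3R,4R,5R)-9-hydroxy-8-oxoeremophila-7(11),9-dien-3-yl (2Z)-2-methyl-4-{[(2Z)-2-methylbut-2-enoyl]oxy}but-2-enoate | C/C=C(/C)C(=O)OC/C=C(/C)C(=O)O[C@@H]1CCC2=C(O)C(=O)C(=C(C)C)C[C@]2(C)[C@H]1C | target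

**Count**

Total steps: 14. Longest linear sequence: 8 steps (steps 1–6, 13, 14, from farnesol).

**Steps most likely to fail**

1. Step 5 (Proposed new method). The enzyme may bind the ketone in another register and oxidise C1, C2 or an alkene, or it may turn over too slowly for preparative use. The fallback uses known chemistry only, sets out from 6 and comes back at 8.
   - DBU in CH2Cl2 conjugates the isopropenyl group to give (4S,5R)-eremophila-7(11),9-dien-8-one F1.
   - Chloranil in refluxing tert-butanol extends the enone to the linear trienone (4S,5R)-eremophila-1,7(11),9-trien-8-one F2, as in the 4-en-3-one to 4,6-dien-3-one dehydrogenation of steroids.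
   - The C3 methylene is now allylic to C1=C2 and gives the most delocalised radical, so Rh2(cap)4/tBuOOH should oxidise it to (4R,5R)-eremophila-1,7(11),9-triene-3,8-dione F3.
   - H2 over RhCl(PPh3)3 saturates only the cis-disubstituted C1=C2 bond, giving (4R,5R)-eremophila-7(11),9-diene-3,8-dione F4.
   - LiAlH(OtBu)3 in THF at −78 °C reduces the saturated C3 ketone in preference to the cross-conjugated one. Attack is from the equatorial side because the axial C5 methyl blocks the axial path, giving 3-epi-isopetasol F5.
   - Mitsunobu inversion (PPh3, diisopropyl azodicarboxylate, 4-nitrobenzoic acid) gives isopetasol 4-nitrobenzoate F6, and K2CO3 in MeOH releases 8, which enters step 6 at the peroxide stage.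

2. Step 4. Hydrogen abstraction may not discriminate well between C8, C1 and the allylic positions of the isopropenyl group, and the enone may be oxidised further at C7. The fallback sets out from 5 and comes back at 6.
   - A Schenck ene reaction with singlet oxygen (O2, tetraphenylporphyrin, light, CH2Cl2, 0 °C) takes a hydrogen from C8, on the more substituted side of the ring alkene, and places oxygen on C10 anti to the C5 methyl. This gives (4S,5R,7R,10R)-10-hydroperoxyeremophila-8,11-diene F7.
   - PPh3 reduces it to (4S,5R,7R,10R)-eremophila-8,11-dien-10-ol F8.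
   - Pyridinium chlorochromate in CH2Cl2 then effects the Babler–Dauben oxidative transposition of this tertiary allylic alcohol to 6.

3. Step 14. The acid may cleave or isomerise the diester side chain before the epoxide has opened, or the C10 cation may rearrange. The fallback sets out from 9 and comes back at 22; it opens the epoxide before the side chain is present.
   - TsOH·H2O in toluene at 60 °C converts 9 into (3R,4R,5R)-3,9-dihydroxyeremophila-7(11),9-dien-8-one F9.
   - TBSCl with Et3N in CH2Cl2 at 0 °C silylates the acidic enol hydroxyl in preference to the hindered secondary alcohol, giving the 9-O-tert-butyldimethylsilyl ether F10.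
   - Yamaguchi acylation with mixed anhydride 20 and DMAP gives the 9-O-silyl ester F11.
   - HF·pyridine in THF at 0 °C removes the silyl group to give 22.

**Further compounds**

F1 | step 5 | (4S,5R)-eremophila-7(11),9-dien-8-one | C1CCC2=CC(=O)C(=C(C)C)C[C@]2(C)[C@H]1C
F2 | step 5 | (4S,5R)-eremophila-1,7(11),9-trien-8-one | C1C=CC2=CC(=O)C(=C(C)C)C[C@]2(C)[C@H]1C
F3 | step 5 | (4R,5R)-eremophila-1,7(11),9-triene-3,8-dione | O=C1C=CC2=CC(=O)C(=C(C)C)C[C@]2(C)[C@H]1C
F4 | step 5 | (4R,5R)-eremophila-7(11),9-diene-3,8-dione | O=C1CCC2=CC(=O)C(=C(C)C)C[C@]2(C)[C@H]1C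
F5 | step 5 | 3-epi-isopetasol, (3S,4R,5R)-3-hydroxyeremophila-7(11),9-dien-8-one | O[C@H]1CCC2=CC(=O)C(=C(C)C)C[C@]2(C)[C@H]1C
F6 | step 5 | isopetasol 4-nitrobenzoate, (3R,4R,5R)-8-oxoeremophila-7(11),9-dien-3-yl 4-nitrobenzoate | O=C(O[C@@H]1CCC2=CC(=O)C(=C(C)C)C[C@]2(C)[C@H]1C)c1ccc(cc1)[N+](=O)[O-]
F7 | step 4 | (4S,5R,7R,10R)-10-hydroperoxyeremophila-8,11-diene | OO[C@@]12CCC[C@H](C)[C@@]1(C)C[C@@H](C(C)=C)C=C2
F8 | step 4 | (4S,5R,7R,10R)-eremophila-8,11-dien-10-ol | O[C@@]12CCC[C@H](C)[C@@]1(C)C[C@@H](C(C)=C)C=C2
F9 | step 14 | (3R,4R,5R)-3,9-dihydroxyeremophila-7(11),9-dien-8-one | O[C@@H]1CCC2=C(O)C(=O)C(=C(C)C)C[C@]2(C)[C@H]1C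
F10 | step 14 | (3R,4R,5R)-9-(tert-butyldimethylsilyloxy)-3-hydroxyeremophila-7(11),9-dien-8-one | O[C@@H]1CCC2=C(O[Si](C)(C)C(C)(C)C)C(=O)C(=C(C)C)C[C@]2(C)[C@H]1C
F11 | step 14 | (3R,4R,5R)-9-(tert-butyldimethylsilyloxy)-8-oxoeremophila-7(11),9-dien-3-yl (2Z)-2-methyl-4-{[(2Z)-2-methylbut-2-enoyl]oxy}but-2-enoate | C/C=C(/C)C(=O)OC/C=C(/C)C(=O)O[C@@H]1CCC2=C(O[Si](C)(C)C(C)(C)C)C(=O)C(=C(C)C)C[C@]2(C)[C@H]1C
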